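## Structural features

The target is a 5-alkylresorcinol: a benzene ring with free hydroxyl groups at C1 and C3 and an unbranched fifteen-carbon chain at C5. The chain runs through seven methylene groups (C1'–C7') to a cis C8'=C9' double bond, then to the only stereocentre, C10' (R), which carries an acetoxy group and a pentyl tail (C11'–C15'). No two stereocentres are adjacent; instead the single stereocentre stands directly next to the single stereogenic alkene, as a (Z)-allylic secondary acetate. This unit is the fragile part. An allylic acetate ionises or transposes under acid or zerovalent palladium, is displaced in the SN2' sense by organocopper reagents, and can pass its acetyl group to a phenoxide. The Z alkene can isomerise, and the acidic, electron-rich resorcinol quenches organometallic reagents. The arene is not the difficulty, since 5-substituted resorcinols can be bought. The difficulty is to create the R carbinol and the Z alkene together under secure control and to join them to a long saturated tether without disturbing either. The key step exploits the fact that O–C10'–C9'=C8'–C7' is the O1–C6–C5=C4–C3 edge of a 3,6-dihydro-2H-pyran whose last ring atom C2 (the future C6') bears an ester. The ring fixes the cis geometry, an oxa-[4+2] cycloaddition makes the O–C10' and C6'–C7' bonds with control of C10', and the ring is reopened later at O–C6'.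

## Logic of the disconnections

16 to 15: the two phenolic O–H bonds are traced back to O–Si bonds. The phenols must be masked through the organomagnesium steps, and silyl ethers are the masks that can be removed last without hydrogenation, strong acid or Lewis acid. The gain is a neutral, lipophilic intermediate. The demand is that unmasking causes no acyl transfer from the C10' oxygen to a liberated phenol.

15 to 14: the ester C–O bond at C10' is cut. Acetylation comes after all carbon–carbon bond formation, because an allylic acetate would not survive a copper-catalysed Grignard coupling whereas the free carbinol does. The forward step is an acylation that does not touch the C10'–O bond.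

14 to 7 and 13: the C4'–C5' bond in the saturated tether is cut. It is an sp3–sp3 bond remote from both the alkene and the stereocentre, so forming it cannot affect either. The cut divides the molecule into a chiral C11 electrophile, 7, and an achiral arylbutyl nucleophile, 13. The forward coupling must tolerate the magnesium alkoxide at C10' and must outrun intramolecular ether formation.

13 to 12, then 12 to 11 and 10, then 11 to 9, then 9 to 8: the C4'–Mg bond comes from the C4'–Br bond of 12. The aryl–C1' bond of 12 is cut to an aryl nucleophile 11 and the symmetrical C4 dielectrophile 10. The O–Si bonds of 9 lead back to 8. This gives the arene arm in two operations from bought materials without palladium or aqueous base. The demand is monosubstitution of 10, met by using it in excess.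

7 to 6, then 6 to 5: the sulfonate O–S bond is removed, and C5' is returned from the alcohol to the ester oxidation level. The simplification is small, but it exposes an ester at C5' with a methylene C6' beside it. The forward steps need hydride reduction that leaves the allylic system alone and discrimination between a primary and a secondary hydroxyl.

5 to 4: a bond is added, in the retrosynthetic sense, between the C10' oxygen and C6', the carbon alpha to the ester. The open-chain hydroxy ester becomes a six-membered cyclic ether. The acyclic problem of Z geometry and a single stereocentre thereby becomes a problem of ring stereochemistry, and the C6' centre so created is disposable. The forward step must break only the C6'–O bond, the one alpha to the ester, and leave the C10'–O bond intact.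

4 to 2 and 3: the O–C10' and C6'–C7' bonds are cut together as a retro-[4+2]. This removes the ring and both stereocentres in one move and leads to an achiral diene and an achiral C2 aldehyde ester. The forward step must control regiochemistry, endo orientation and the face of the carbonyl group.

2 to 1: the terminal C=C bond of the diene (future C7'–C8') is cut by olefination logic. Compound 1 already holds the E alkene and the pentyl group, so one methylenation suffices. The demand is only that the E geometry be preserved.

## Other disconnections considered

Alternative 1: The cut is the C8'=C9' double bond itself, made inside a five-membered ring in which boron and the C10' oxygen form the tether; a second cut at C7'–C8' then attaches the rest of the chain. In the forward sense (R)-oct-1-en-3-ol A2 would be converted into its mixed butyl vinylboronate A3. The second-generation Grubbs catalyst would close A3 by ring-closing metathesis, with extrusion of the volatile C2 alkene, to the oxaborole A1. Suzuki–Miyaura coupling of the alkenyl–boron bond of A1 with 1-(7-bromoheptyl)-3,5-bis(tert-butyldimethylsilyloxy)benzene A4 would then give 14 directly, and the chosen end-game would follow.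
- In favour: the five-membered ring enforces the Z geometry as firmly as the dihydropyran does. The stereocentre arrives ready-made in A2 and never faces a selectivity question. A1 is two operations from A2.
- Against: coupling an alkenylboron species with an unactivated primary alkyl bromide that has beta-hydrogens is the demanding kind of Suzuki–Miyaura reaction (slow oxidative addition, beta-hydride elimination). A1 is moisture-sensitive. A4 needs a seven-carbon linker and so a sequence of its own. The chirality is bought or resolved, not created.
- Comparison: on structure both plans hide the cis alkene in a ring, and on security of the Z geometry the alternative is the equal of the chosen plan. On security of the C10' configuration the alternative is the better, because the chosen plan depends on facial and endo selectivity and on relay through a centre that is later destroyed. On mechanism the chosen plan joins its fragments by a copper-catalysed sp3–sp3 displacement, which is more dependable than the sp2–sp3 palladium coupling the alternative needs at its decisive junction. In step count the two are close, and the alternative may be one step shorter in its longest line if A2 is purchased. The chosen plan is kept because it makes the stereocentre catalytically from achiral C8 and C2 feedstocks and places its one delicate step early, on cheap material.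

Alternative 2: The cut lies in the arene: two ring bonds (C3–C4 and C5–C6) are disconnected so that the resorcinol arises from a four-carbon and a two-carbon piece. In the forward sense the cyclobutenone A6, which already carries the complete silyl-protected side chain, would be heated with ethoxyacetylene A7. Electrocyclic opening to a vinylketene, regioselective [2+2] cycloaddition with A7, opening of the new four-membered ring to a dienylketene, 6-pi electrocyclisation and tautomerisation should give the resorcinol monoethyl ether A5.
- In favour: a metal-free pericyclic cascade under neutral thermal conditions, with the 1,3,5 pattern fixed by the mechanism. The silyl ether and the Z alkene should tolerate it.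
- Against: the arene is the one part of 16 that is commercially available (as 8). The real problem, C10' and the Z alkene, is not addressed and would have to be solved beforehand and carried through the cyclobutenone synthesis. The O-ethyl group of A5 calls for ether cleavage by a strong Lewis acid or hot thiolate, which the Z-allylic oxygen function would not survive; a silyloxyalkyne would have to replace A7. The final silyl-to-acetyl exchange at C10' would have to be done beside two free phenols.
- Comparison: on structure the regiochemical certainty of the arene is equal in both plans. On mechanism the alternative is the better in atom economy and in needing no metal at its key step. On step economy it is clearly the worse: it is linear, it builds what can be bought, and it adds a deprotection that threatens the allylic unit.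

Alternative 3: The cut is the arene C1–C6 bond, so that the ring unfolds to a linear tetraketide. In the forward sense the trioxo ester A9 would be treated with mild base. The C2 enolate would add to the C7 ketone, and the aldol product would dehydrate and enolise to the 2,4-dihydroxy-6-alkylbenzoate A8. Saponification, decarboxylation and exchange of the silyl group for acetyl would then be needed.
- In favour: the closure is biomimetic and ionic under mild conditions, the regiochemistry is built in, and no transition metal is needed. If carboxylated congeners of 16 were wanted, A8 would be a direct entry, and on that count the alternative is the better plan.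
- Against: A9 is a sensitive poly-beta-carbonyl compound that requires polyanion acylation chemistry. Its cyclisation competes with pyrone formation. An extra carbon must be removed by hydrolysis and decarboxylation under conditions that stress the Z-allylic silyl ether. C10' must again be acetylated selectively in the presence of free phenols.
- Comparison: on structure, A8 and 14 reach the same arene pattern with equal certainty. On mechanism the aldol closure is as benign towards C10' and the alkene as the chosen copper coupling, so the two are equal there. On step economy the alternative is much the longer, since the chiral chain must be made first and then carried through ring construction and decarboxylation.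

Key step: step 2

Remarks and assumptions on the chemistry:
- Side-chain atoms are numbered C1' (benzylic) to C15'; the target is (8'Z,10'R).
- Structure check: in 4 the (2R,6R) descriptor pair is the cis isomer, and C6 of 4 becomes C10' of 16 with unchanged priorities, so R is carried through. No structure needed correction.
- Assumption: the sense of induction is taken from the square-planar chelate model, in which the (R,R)-tert-butyl ligand leaves the Re face of bound 3 open. If the cycloadduct shows the opposite sense, the (S,S)-ligand is used and nothing else changes.
- Design choice: the arylbutyl unit is built from 8 and 10 by Grignard chemistry alone. This is shorter than a hydroboration and cross-coupling sequence and keeps the aryl silyl ethers away from aqueous base.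

## Steps

Step 1
Reactants: 1 (E)-oct-2-enal
Product: 2 (E)-nona-1,3-diene
Conditions: Ph3PCH3Br (1.2 equiv), KOt-Bu (1.15 equiv), THF, 0 °C → rt
Reagents that add atoms: methyltriphenylphosphonium bromide, C[P+](c1ccccc1)(c1ccccc1)c1ccccc1.[Br-]
Why: Wittig methylenation of an enal; the unstabilised ylide adds 1,2 to the aldehyde and the existing E alkene is not touched, so the diene geometry is that of 1; any Z contaminant cannot reach the s-cis conformation easily and is rejected in step 2.

Step 2
Reactants: 2 (E)-nona-1,3-diene; 3 ethyl glyoxylate (freshly distilled monomer)
Product: 4 ethyl (2R,6R)-6-pentyl-3,6-dihydro-2H-pyran-2-carboxylate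
Conditions: Cu(OTf)2 (10 mol %), (R,R)-tBu-box [2,2'-(propane-2,2-diyl)bis((4R)-4-tert-butyl-4,5-dihydrooxazole)] (11 mol %), 2 (1.5 equiv), CH2Cl2, 0 °C → rt
Reagents that add atoms: none
Why: This is an oxa-Diels–Alder reaction of a glyoxylate ester with an unactivated diene under a C2-symmetric bis(oxazoline) complex of divalent copper, and the closest known reaction type is the copper–bis(oxazoline)-catalysed cycloaddition of glyoxylates with simple 1,3-dienes. Compound 3 binds copper through both the aldehyde and the ester carbonyl oxygen, which lowers its LUMO and holds it s-cis in the ligand plane. Bond formation is concerted but asynchronous: the unsubstituted terminus C1 of 2 attacks the aldehyde carbon first (the future C6'–C7' bond), positive charge builds at the pentyl-bearing terminus C4, and the oxygen bonds there (the future O–C10' bond), which fixes the 2,6 substitution pattern. The six-membered ring is closed in this same suprafacial [4+2] event; in the stepwise limit the closure is collapse of the copper-bound alkoxide onto the terminus of the allyl cation. The C2 centre is set by the ligand: the tert-butyl group of the (R,R)-ligand is expected to cover the Si face of the chelated aldehyde, so the diene adds to the Re face and C2 becomes R. The C6 centre is set relative to C2 by the endo position of the ester together with the fixed E geometry of 2, which places pentyl and ester cis and makes C6, the future C10', R. The step needs regioselectivity, endo selectivity, facial selectivity and cycloaddition in preference to proton loss (the carbonyl-ene or Prins pathway); diene polarisation, two-point binding of 3 and the weakly basic triflate medium are expected to secure these. The minor trans isomer is to be removed by chromatography at this stage, because after ring opening it would give the enantiomer of 5.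

Step 3
Reactants: 4 ethyl (2R,6R)-6-pentyl-3,6-dihydro-2H-pyran-2-carboxylate
Product: 5 ethyl (4Z,6R)-6-hydroxyundec-4-enoate
Conditions: SmI2 (2.5 equiv), HMPA (8 equiv), MeOH (3 equiv), THF, 0 °C
Reagents that add atoms: none
Why: SmI2-mediated reductive cleavage of an alpha-alkoxy ester: electron transfer to the ester gives a ketyl that expels the ring oxygen as an alkoxide, a second electron gives the samarium enolate, and MeOH protonates it at C2; the C6–O bond (future C10'–O) is not alpha to a carbonyl group and stays, the C2 centre is erased, and the intermediate radical is homoallylic and not allylic, so the Z alkene should be retained.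

Step 4
Reactants: 5 ethyl (4Z,6R)-6-hydroxyundec-4-enoate
Product: 6 (4Z,6R)-undec-4-ene-1,6-diol
Conditions: LiAlH4 (1.5 equiv), THF, 0 °C; aq. potassium sodium tartrate
Reagents that add atoms: none
Why: Hydride reduction of an ester to a primary alcohol; the isolated Z alkene and the allylic alkoxide are inert to LiAlH4 at 0 °C, and no bond at the stereocentre is involved.

Step 5
Reactants: 6 (4Z,6R)-undec-4-ene-1,6-diol
Product: 7 (4Z,6R)-6-hydroxyundec-4-en-1-yl 4-methylbenzenesulfonate
Conditions: TsCl (1.05 equiv), Et3N (1.5 equiv), Me3N·HCl (10 mol %), CH2Cl2, 0 °C
Reagents that add atoms: 4-methylbenzenesulfonyl chloride, Cc1ccc(S(=O)(=O)Cl)cc1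
Why: Chemoselective sulfonylation: the unhindered primary hydroxyl reacts much faster than the secondary allylic one under amine-catalysed tosylation with one equivalent of TsCl; 7 is to be used promptly and kept cold.

Step 6
Reactants: 8 5-bromobenzene-1,3-diol
Product: 9 1-bromo-3,5-bis(tert-butyldimethylsilyloxy)benzene
Conditions: TBSCl (2.4 equiv), imidazole (5 equiv), DMF, rt
Reagents that add atoms: tert-butyldimethylsilyl chloride, CC(C)(C)[Si](C)(C)Cl
Why: Standard silylation of phenols with a silyl chloride and imidazole; aryl silyl ethers of this type tolerate Grignard formation and are removable by fluoride at the end.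

Step 7
Reactants: 9 1-bromo-3,5-bis(tert-butyldimethylsilyloxy)benzene; 10 1,4-dibromobutane
Product: 12 1-(4-bromobutyl)-3,5-bis(tert-butyldimethylsilyloxy)benzene, via aryl Grignard reagent 11 (not isolated)
Conditions: Mg, I2 (cat.), THF, reflux; then added to 10 (4 equiv), Li2CuCl4 (3 mol %), THF, −10 → 0 °C
Reagents that add atoms: none
Why: Aryl Grignard formation followed by Li2CuCl4-catalysed sp2–sp3 cross-coupling with a primary alkyl bromide; the excess of 10 makes a second substitution statistically unimportant, and the silyloxy groups are meta to the carbanion, so silyl migration to carbon is not possible.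

Step 8
Reactants: 12 1-(4-bromobutyl)-3,5-bis(tert-butyldimethylsilyloxy)benzene; 7 (4Z,6R)-6-hydroxyundec-4-en-1-yl 4-methylbenzenesulfonate
Product: 14 (8Z,10R)-1-[3,5-bis(tert-butyldimethylsilyloxy)phenyl]pentadec-8-en-10-ol, via alkyl Grignard reagent 13 (not isolated)
Conditions: 12 (2.6 equiv), Mg, THF, 40 °C; then 7 (1.0 equiv), Li2CuCl4 (5 mol %), THF, −40 → 0 °C; aq. NH4Cl
Reagents that add atoms: none
Why: Copper-catalysed sp3–sp3 cross-coupling of a primary alkyl Grignard reagent with a primary tosylate; the first equivalent of 13 turns the C10' hydroxyl into its magnesium alkoxide, which is not a leaving group and is a poor nucleophile at low temperature, and the new C4'–C5' bond is remote from the Z alkene and from C10', so neither should be affected.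

Step 9
Reactants: 14 (8Z,10R)-1-[3,5-bis(tert-butyldimethylsilyloxy)phenyl]pentadec-8-en-10-ol
Product: 15 (8Z,10R)-1-[3,5-bis(tert-butyldimethylsilyloxy)phenyl]pentadec-8-en-10-yl acetate
Conditions: Ac2O (2 equiv), pyridine, DMAP (5 mol %), CH2Cl2, 0 °C → rt
Reagents that add atoms: acetic anhydride, CC(=O)OC(C)=O
Why: DMAP-catalysed O-acylation of a secondary allylic alcohol; the C10'–O bond is not broken, so the configuration is retained, and the basic, non-ionising conditions avoid allylic transposition.

Step 10
Reactants: 15 (8Z,10R)-1-[3,5-bis(tert-butyldimethylsilyloxy)phenyl]pentadec-8-en-10-yl acetate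
Product: 16 (8Z,10R)-1-(3,5-dihydroxyphenyl)pentadec-8-en-10-yl acetate (target)
Conditions: TBAF (2.4 equiv), AcOH (2.6 equiv), THF, 0 °C
Reagents that add atoms: none
Why: Fluoride-induced cleavage of aryl silyl ethers, which are especially labile because phenoxide is a good leaving group from silicon; the acetic acid buffer protonates the phenoxide as it forms, so that acyl transfer from C10' and ester cleavage should be suppressed.

## Compound list

1 | (E)-oct-2-enal | CCCCC/C=C/C=O | starting material
2 | (E)-nona-1,3-diene | C=C/C=C/CCCCC | intermediate
3 | ethyl glyoxylate | CCOC(=O)C=O | starting material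
4 | ethyl (2R,6R)-6-pentyl-3,6-dihydro-2H-pyran-2-carboxylate | CCCCC[C@@H]1C=CC[C@H](C(=O)OCC)O1 | intermediate
5 | ethyl (4Z,6R)-6-hydroxyundec-4-enoate | CCCCC[C@H](/C=C\CCC(=O)OCC)O | intermediate
6 | (4Z,6R)-undec-4-ene-1,6-diol | CCCCC[C@H](/C=C\CCCO)O | intermediate
7 | (4Z,6R)-6-hydroxyundec-4-en-1-yl 4-methylbenzenesulfonate | CCCCC[C@H](/C=C\CCCOS(=O)(=O)c1ccc(C)cc1)O | intermediate
8 | 5-bromobenzene-1,3-diol | Oc1cc(O)cc(Br)c1 | starting material
9 | 1-bromo-3,5-bis(tert-butyldimethylsilyloxy)benzene | Brc1cc(O[Si](C)(C)C(C)(C)C)cc(O[Si](C)(C)C(C)(C)C)c1 | intermediate
10 | 1,4-dibromobutane | BrCCCCBr | starting material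
11 | [3,5-bis(tert-butyldimethylsilyloxy)phenyl]magnesium bromide | Br[Mg]c1cc(O[Si](C)(C)C(C)(C)C)cc(O[Si](C)(C)C(C)(C)C)c1 | intermediate (not isolated)
12 | 1-(4-bromobutyl)-3,5-bis(tert-butyldimethylsilyloxy)benzene | BrCCCCc1cc(O[Si](C)(C)C(C)(C)C)cc(O[Si](C)(C)C(C)(C)C)c1 | intermediate
13 | {4-[3,5-bis(tert-butyldimethylsilyloxy)phenyl]butyl}magnesium bromide | Br[Mg]CCCCc1cc(O[Si](C)(C)C(C)(C)C)cc(O[Si](C)(C)C(C)(C)C)c1 | intermediate (not isolated)
14 | (8Z,10R)-1-[3,5-bis(tert-butyldimethylsilyloxy)phenyl]pentadec-8-en-10-ol | CCCCC[C@H](/C=C\CCCCCCCc1cc(O[Si](C)(C)C(C)(C)C)cc(O[Si](C)(C)C(C)(C)C)c1)O | intermediate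
15 | (8Z,10R)-1-[3,5-bis(tert-butyldimethylsilyloxy)phenyl]pentadec-8-en-10-yl acetate | CCCCC[C@H](/C=C\CCCCCCCc1cc(O[Si](C)(C)C(C)(C)C)cc(O[Si](C)(C)C(C)(C)C)c1)OC(C)=O | intermediate
16 | (8Z,10R)-1-(3,5-dihydroxyphenyl)pentadec-8-en-10-yl acetate | CCCCC[C@H](/C=C\CCCCCCCc1cc(O)cc(O)c1)OC(C)=O | target

## Step count and least certain steps

Total step count: 10. Longest linear sequence: 8 steps (steps 1, 2, 3, 4, 5, 8, 9, 10); steps 6 and 7 form a two-step side arm that joins at step 8.

Step 2 (key step). The unactivated 1-alkyl diene is a weak partner for copper-bound glyoxylate. Oligomerisation of 3, proton loss from the cation-like intermediate (ene or Prins pathway), or incomplete endo and facial selectivity may therefore compete. Any shortfall in facial selectivity lowers the enantiomeric purity at C10', and any trans isomer that is not removed becomes the enantiomer after step 3. The fallback sets out from 1, comes back at 6, and replaces steps 2 to 4 with reagent-controlled known chemistry. Luche reduction of 1 (NaBH4, CeCl3·7H2O, MeOH) would give (E)-oct-2-en-1-ol F1. Sharpless asymmetric epoxidation (Ti(Oi-Pr)4, (−)-diethyl D-tartrate, t-BuOOH, 4 Å sieves, CH2Cl2, −20 °C) would give [(2R,3R)-3-pentyloxiran-2-yl]methanol F2. Appel chlorination (PPh3, CCl4, NaHCO3) would give (2S,3R)-2-(chloromethyl)-3-pentyloxirane F3. Excess n-BuLi in THF at −78 °C would open the epoxide by elimination and then eliminate chloride to give (R)-oct-1-yn-3-ol F4, with the carbinol C–O bond untouched. The dianion of F4 (n-BuLi, THF/DMPU) would be C-alkylated with 2-(3-bromopropoxy)tetrahydro-2H-pyran to give (6R)-1-(tetrahydro-2H-pyran-2-yloxy)undec-4-yn-6-ol F5. Semi-hydrogenation over Pd/CaCO3 poisoned with Pb(OAc)2 and quinoline would give (4Z,6R)-1-(tetrahydro-2H-pyran-2-yloxy)undec-4-en-6-ol F6, and PPTS in MeOH would release 6.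

Step 3. Electron transfer to an unstrained alpha-alkoxy ester may be slow, and the departing alkoxide remains tethered, so that incomplete cleavage or competing reduction at the ester carbonyl may occur. The fallback sets out from 4, comes back at 6, and opens the ring by a Boord-type reductive fragmentation instead of at the ester. LiAlH4 would reduce 4 to [(2R,6R)-6-pentyl-3,6-dihydro-2H-pyran-2-yl]methanol F7. I2, PPh3 and imidazole would give (2R,6R)-2-(iodomethyl)-6-pentyl-3,6-dihydro-2H-pyran F8. Zinc dust in refluxing EtOH would insert into the C–I bond and expel the ring oxygen to give (4Z,6R)-undeca-1,4-dien-6-ol F9. Hydroboration of the terminal alkene of F9 with 9-BBN (2.2 equiv, the hydroxyl consuming one), followed by H2O2 and NaOH, would give 6.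

Step 8. Incomplete formation or Wurtz-type homocoupling of the functionalised Grignard reagent, its consumption by the free hydroxyl, and slow intramolecular O-alkylation of the magnesium alkoxide onto the tosylate (closure of a seven-membered ether) would each lower conversion. The fallback sets out from 7, comes back at 14, and moves the arene attachment to the aryl–C1' bond. Compound 7 would be coupled with commercial but-3-enylmagnesium bromide (large excess, Li2CuCl4 cat., THF, −40 → 0 °C) to give (6R,7Z)-pentadeca-7,14-dien-6-ol F10. Hydroboration of its terminal alkene with 9-BBN (2.2 equiv) would give 9-[(8Z,10R)-10-hydroxypentadec-8-en-1-yl]-9-borabicyclo[3.3.1]nonane F11, the cis-disubstituted allylic alkene reacting far more slowly. B-alkyl Suzuki–Miyaura coupling of F11 with 9 (PdCl2(dppf), K3PO4·H2O, THF/DMF, 40 °C) would give 14. The allylic position is still a free alcohol at this stage and so is not ionised by zerovalent palladium.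

Step 10. Acyl transfer from the C10' oxygen to a liberated phenoxide, or fluoride- and base-promoted loss of the acetate, may accompany desilylation. The fallback sets out from 14, comes back at 16, and reverses the order of unmasking and acylation. TBAF in THF would convert 14 into 5-[(8Z,10R)-10-hydroxypentadec-8-en-1-yl]benzene-1,3-diol F12. Ac2O, pyridine and DMAP would give 5-[(8Z,10R)-10-acetoxypentadec-8-en-1-yl]-1,3-phenylene diacetate F13. Chemoselective aminolysis of the two aryl acetates with pyrrolidine (2.2 equiv, THF, 0 °C) would give 16, since aryl esters are cleaved by amines much faster than a secondary alkyl acetate.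

## Further compounds

F1 | step 2 | (E)-oct-2-en-1-ol | CCCCC/C=C/CO
F2 | step 2 | [(2R,3R)-3-pentyloxiran-2-yl]methanol | CCCCC[C@H]1O[C@@H]1CO
F3 | step 2 | (2S,3R)-2-(chloromethyl)-3-pentyloxirane | CCCCC[C@H]1O[C@@H]1CCl
F4 | step 2 | (R)-oct-1-yn-3-ol | CCCCC[C@@H](O)C#C
F5 | step 2 | (6R)-1-(tetrahydro-2H-pyran-2-yloxy)undec-4-yn-6-ol | CCCCC[C@@H](O)C#CCCCOC1CCCCO1
F6 | step 2 | (4Z,6R)-1-(tetrahydro-2H-pyran-2-yloxy)undec-4-en-6-ol | CCCCC[C@H](/C=C\CCCOC1CCCCO1)O
F7 | step 3 | [(2R,6R)-6-pentyl-3,6-dihydro-2H-pyran-2-yl]methanol | CCCCC[C@@H]1C=CC[C@H](CO)O1
F8 | step 3 | (2R,6R)-2-(iodomethyl)-6-pentyl-3,6-dihydro-2H-pyran | CCCCC[C@@H]1C=CC[C@H](CI)O1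
F9 | step 3 | (4Z,6R)-undeca-1,4-dien-6-ol | CCCCC[C@H](/C=C\CC=C)O
F10 | step 8 | (6R,7Z)-pentadeca-7,14-dien-6-ol | CCCCC[C@H](/C=C\CCCCCC=C)O
F11 | step 8 | 9-[(8Z,10R)-10-hydroxypentadec-8-en-1-yl]-9-borabicyclo[3.3.1]nonane | CCCCC[C@H](/C=C\CCCCCCCB1C2CCCC1CCC2)O
F12 | step 10 | 5-[(8Z,10R)-10-hydroxypentadec-8-en-1-yl]benzene-1,3-diol | CCCCC[C@H](/C=C\CCCCCCCc1cc(O)cc(O)c1)O
F13 | step 10 | 5-[(8Z,10R)-10-acetoxypentadec-8-en-1-yl]-1,3-phenylene diacetate | CCCCC[C@H](/C=C\CCCCCCCc1cc(OC(C)=O)cc(OC(C)=O)c1)OC(C)=O
A1 | alternative 1 | (R)-2-butoxy-5-pentyl-2,5-dihydro-1,2-oxaborole | CCCCC[C@@H]1C=CB(OCCCC)O1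
A2 | alternative 1 | (R)-oct-1-en-3-ol | CCCCC[C@@H](O)C=C
A3 | alternative 1 | butyl (R)-oct-1-en-3-yl vinylboronate | CCCCC[C@@H](OB(C=C)OCCCC)C=C
A4 | alternative 1 | 1-(7-bromoheptyl)-3,5-bis(tert-butyldimethylsilyloxy)benzene | BrCCCCCCCc1cc(O[Si](C)(C)C(C)(C)C)cc(O[Si](C)(C)C(C)(C)C)c1
A5 | alternative 2 | 3-ethoxy-5-[(8Z,10R)-10-(tert-butyldimethylsilyloxy)pentadec-8-en-1-yl]phenol | CCCCC[C@H](/C=C\CCCCCCCc1cc(O)cc(OCC)c1)O[Si](C)(C)C(C)(C)C
A6 | alternative 2 | 3-[(8Z,10R)-10-(tert-butyldimethylsilyloxy)pentadec-8-en-1-yl]cyclobut-2-en-1-one | CCCCC[C@H](/C=C\CCCCCCCC1=CC(=O)C1)O[Si](C)(C)C(C)(C)C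
A7 | alternative 2 | ethoxyacetylene | CCOC#C
A8 | alternative 3 | methyl 2,4-dihydroxy-6-[(8Z,10R)-10-(tert-butyldimethylsilyloxy)pentadec-8-en-1-yl]benzoate | CCCCC[C@H](/C=C\CCCCCCCc1cc(O)cc(O)c1C(=O)OC)O[Si](C)(C)C(C)(C)C
A9 | alternative 3 | methyl (15Z,17R)-17-(tert-butyldimethylsilyloxy)-3,5,7-trioxodocos-15-enoate | CCCCC[C@H](/C=C\CCCCCCCC(=O)CC(=O)CC(=O)CC(=O)OC)O[Si](C)(C)C(C)(C)C
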